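All constants are assumed; the rest is arithmetic.

A neighbour flask charged with 0.022 M of partner made me ask of this flask, with 0.0555 M, how much of the second intermediate from partner meets open intermediate before it decomposes.

substrate 0.037 M; partner 0.0555 M; time 25 h

1. which holds at 25 h: what has brought the reaction to rest, or that it has not come to rest (it is still moving / all of the substrate has reacted / forward and back rates have come level)
2. product at 25 h, in percent of the substrate charged

- amounts and yields of product count crystals too
- given per volume of solution although it is solid: crystals
- the reaction counts as stopped when no species that holds the substrate changes by six tenths of a point or more over the second half of the time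
- run time (flask): 25 h

    partner → second intermediate (k1 = 0.053 min⁻¹)
    open intermediate + second intermediate → product (k2 = 35 M⁻¹ min⁻¹)
    crystals ⇌ product, rate k3*(cs3 - [product]) while solid is left; crystals form when [product] > cs3 (cs3 = 11 mM, k3 = 0.81 min⁻¹)
    second intermediate → decomposed reagent (k4 = 0.014 min⁻¹)
    partner ⇌ dormant form (K5 = 0.92, k5 = 0.048 min⁻¹)
    substrate ⇌ open intermediate (K6 = 0.42, k6 = 0.59 min⁻¹)

Partner turns into second intermediate with a half-life of 0.22 h by that step alone, far shorter than the 25 h of the run, so I reckoned on the contest for second intermediate. It either meets open intermediate or decomposes. I replaced the falling curve of substrate and open intermediate together by its mean, half the charge. That pair relaxes with a half-life of 0.347 min, quicker than partner falls, so I took 29.6% of it as open intermediate, a mean of 5.47 mM. Capture then ran at 0.192 min⁻¹ against decomposition at 0.014 min⁻¹. The capture share, capture over capture plus decomposition, came to 93.2%. Times partner, that gave a capacity of 0.0517 M, more than the 0.037 M of substrate. At half that mean, the capacity was still 0.0484 M, above the substrate. So I expected a yield of 100%.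

The forecast gave all of the substrate has reacted and 100%, on the ground that “the open intermediate captures it far faster than it decomposes”.

The simulation gave all of the substrate has reacted and >99.9%. In this flask product already stood at >99.9% after 2.50 h.

In this flask the surplus over the substrate appeared as decomposed reagent, 0.0185 M, matching partner less substrate. In the neighbour flask, partner stood below substrate, so I took the mean of substrate and open intermediate together as 0.0260 M. That gave a capture share of 95.1% and a reckoned product of 56.5%. The neighbour flask held 56.4% product, with partner, its limiting reagent, at 0% and substrate at 30.7%.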